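# Late-stage furan cycloaddition route to CNP0602535.1 (29)

## The problem

The target 29 is a 2,3,4,7-tetrahydrooxepine (O1, C2–C7, C5=C6) with all its functionality on two ring atoms. C6 carries a (3E)-4-methylpent-3-enyl chain that ends in an allylic (E)-p-coumarate. The fully substituted C2 carries a free carboxylic acid and a CH2–C(=O) arm whose carbonyl is bonded to a 2,5-dihydroxyphenyl ring (ring A). C2 is the only stereocentre, a tetrasubstituted carbon inside a tertiary ether, so it must be set absolutely by a catalyst or a chiral-pool element, nothing else can relay or repair it, and its ether bond cannot be made by substitution at that carbon. The remaining selectivity questions are positional and geometric: the ring olefin must sit at C5=C6 (not C4=C5 or C6=C7) and both side-chain olefins must be E. The ketone is β to the ring oxygen, so base or hot acid can expel O1 by retro-oxa-Michael reaction, after which the ortho-hydroxyl of ring A can close a chromanone. The allylic ester is sensitive to hydroxide, hydride and zerovalent palladium, the hydroquinone is easily oxidised, and the acid must be released without saponification. The enabling feature is ring A: a benzene with acyl at C1', oxygen at C2' and oxygen at C5' is what a 2-alkoxyfuran gives with a terminal ynone once the oxygen bridge opens, so the whole arene can be grown last on a C(=O)–C≡CH group attached through the methylene to C2.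

## Retrosynthesis

**Protecting-group bonds (29 ⇒ 28 ⇒ 26).** 29 is traced to 28, in which the acid is a tert-butyl ester and the coumarate phenol a tert-butyl ether. Both O–C bonds break in one acidolysis that releases only isobutene; an alkyl ester would need hydroxide, which the allylic ester and the β-alkoxy ketone would not survive. 28 comes from the 5-hydroxy-2-methoxyphenyl ketone 26 by replacing the O-methyl group with hydrogen. Because 26 is a 4-methoxyphenol, this is done by oxidation to acylquinone 27 and reduction. A Lewis-acid dealkylation would compete for the tert-butyl groups and the allylic C–O bonds. The oxidant must spare the coumarate ring, which is why that ring is still an ether at this stage.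

**Ring A (26 ⇒ 23 + 24).** Cutting ring A at C1'–C2' and C5'–C6' returns 2-methoxyfuran 24 and the terminal ynone 23. Adding a protected 2,5-dioxygenated aryl metal to an acyl derivative would bring the ring in intact, but it would force a doubly protected, oxidation-prone arene through an organometallic step beside the cinnamate. The cycloaddition needs no reagent and leaves one phenol already free. The precursor is simpler by a whole ring, two carbons standing for six. The forward reaction must place the acyl group next to the methoxy group and must choose the ynone over every other π bond.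

**Ynone (23 ⇒ 21 + 22).** The C(=O)–C≡ bond is cut to Weinreb amide 21 and ethynylmagnesium bromide 22. The route through an aldehyde, an alkynol and an oxidation costs three steps and a protecting group on the arm, whereas the amide is in place from step 4 and gives the ynone in one step. The price is chemoselectivity: 22 must attack the amide and neither the cinnamate nor the tert-butyl ester.

**Ester (21 ⇒ 17 + 20; 17 ⇒ 16; 20 ⇒ 18 + 19).** The allylic ester C–O bond is cut to alcohol 17 and acid 20. The ester is attached only after the palladium and ruthenium steps, because an allylic carboxylate could ionise under zerovalent palladium in the presence of an organozinc. Until then the oxygen is a silyl ether (16). Acid 20 comes in one condensation from aldehyde 18 and malonic acid 19, with the phenol already protected as the ether that the last step removes.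

**Ring olefin (16 ⇒ 15).** The oxepine is opened at C5=C6 to diene 15, a but-3-enyl group on C2 and a 1,1-disubstituted allyl ether on O1. Cutting O1–C7 instead (cycloetherification onto an allylic halide) invites SN2' closure to a vinyl tetrahydrofuran and needs a Z-trisubstituted olefin made beforehand. Metathesis fixes the olefin at C5=C6 by construction. It must form a trisubstituted olefin in a seven-membered ring and ignore the side-chain olefin.

**Side chain (15 ⇒ 10 + 14; 14 ⇐ 13 ⇐ 12 ⇐ 11).** The C6–CH2 bond is cut between the vinyl bromide 10 and the primary alkylzinc 14. Cutting one bond further out, between the two methylene groups, would be an allyl–allyl coupling with regiochemical ambiguity on both partners. Alkylating alcohol 8 directly with the complete side-chain allylic bromide would spend a multistep fragment in the least efficient step of the route. Bromide 13 is two steps from commercial 11 by allylic oxidation (12) and silylation.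

**Tertiary ether (10 ⇒ 8 + 9).** The O1–C7 bond is cut to tertiary alcohol 8 and 2,3-dibromopropene 9, the smallest and most reactive electrophile that still carries the vinyl bromide. The forward reaction asks a hindered but ester-stabilised alkoxide to undergo SN2 displacement. The arm is an amide at this point so that no enolisable thioester or ketone is exposed to base.

**Stereocentre (8 ⇒ 7 ⇒ 5 + 2; 5 ⇒ 3 + 4; 2 ⇐ 1).** The C2–CH2 bond is cut by an aldol disconnection to keto ester 5 and silyl ketene thioacetal 2. A copper–bis(oxazoline) catalyst sets the only stereocentre in this step, and thioester 7 is then converted into amide 8. A chiral-pool entry through alkylation of a hydroxy-acid-derived dioxolanone enolate would give the same centre with certainty. It accepts only activated halides, however, so the but-3-enyl group and the tert-butyl ester would cost about five further steps. Keto ester 5 is one Grignard addition from 3 and 4, and 2 is one silylation from 1.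

## Roads not taken

**Alternative 1:** The seven-membered ring is grown from a six-membered one. Dibromocarbene is added to the enol ether of a 3,4-dihydro-2H-pyran to give the bicyclic gem-dibromocyclopropane A2. AgOAc in methanol then removes the endo bromide while the fused C5–C7 bond opens, methanol caps the oxocarbenium ion at C7, and the bromo-oxepine acetal A1 results with the double bond at C5=C6.
- Merits: the six-membered precursor closes easily, so the tertiary ether is easier to make than by the intermolecular etherification of 8 (step 5 here). The vinyl bromide at C6 is an excellent handle for the same sp2–sp3 coupling used in the chosen plan.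
- Weak points: the C7 methoxy group must be removed afterwards by ionic reduction through an allylic oxocarbenium ion that can take hydride at C7 or C5, so the olefin position is put at risk again. The C2 arm of A1 is an arylalkyne that still needs regioselective hydration beside a propargylic tertiary ether. The hydroquinone travels as a bis-silyl ether through carbene, silver and hydride chemistry.
- Comparison: step counts are close, but cyclopropanation, expansion and acetal reduction replace a single metathesis. Against the easier ether bond the chosen plan sets an olefin position that is never in doubt and an arene that needs no protection until it exists.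

**Alternative 2:** The ring is closed by the C6–C7 bond. The tertiary alcohol is carried as its methoxymethyl ether in A4, which also holds a (Z)-vinylsilane with silicon on C6. SnCl4 ionises the acetal, the oxocarbenium carbon (the future C7) attacks the silicon-bearing carbon, and loss of the silyl group leaves C5=C6 in the protected oxepine A3.
- Merits: silicon dictates the olefin position. The tertiary C–O bond is made with a reactive chloromethyl ether, which is clearly easier than step 5 here. A3 already contains ring A and the side chain, so it is closer to the target than 16.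
- Weak points: A4 needs a stereodefined trisubstituted vinylsilane carrying both chains, a multistep task in itself. A seven-membered ring is closed by a cationic cyclisation in which protodesilylation and loss of formaldehyde compete. SnCl4 meets a β-alkoxy aryl ketone, an allylic silyl ether and a silylated hydroquinone in one flask.
- Comparison: this road is better at the ether bond and equal in olefin control, and it would be the first choice if step 5 failed. The chosen plan sets against it a neutral, catalytic ring closure, much simpler partners (9, 13) and the late arene.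

**Alternative 3:** The ring is closed at O1–C7. Rh2(OAc)4 decomposes the terminal diazoketone A6, and the tertiary hydroxyl on C2 inserts into the rhodium carbenoid to give the oxepan-3-one A5, with the ketone at C6 of the target numbering.
- Merits: O–H insertion is largely indifferent to hindrance at the alcohol, so this is the most dependable of the four ways of making the tertiary ether. Seven-membered cyclic ethers are known to form this way.
- Weak points: A5 has a ketone where the target has a substituted olefin. Enol triflate formation must choose C5 over C7, and C7, flanked by carbonyl and ether oxygen, is the more readily enolised site. Organometallic addition and dehydration has the same ambiguity plus an exocyclic option. The aryl ketone must be masked as a dioxolane against the carbenoid and unmasked later with acid, and the diazoketone needs diazomethane-type reagents.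
- Comparison: better than the chosen plan at the ether bond, worse at the olefin. The chosen plan sets against it a metathesis that defines C5=C6 unambiguously and two fewer redox or protecting-group adjustments.

Key step: step 14

Assumption: the facial preference established for pyruvate esters under Cu(OTf)2/tert-butyl-bis(oxazoline) catalysis is taken to hold for keto ester 5, so the (R,R)-ligand is assigned to the (2R)-adduct 7.

## Route

Step 1
Reactants: 1 S-tert-butyl ethanethioate
Product: 2 1-(tert-butylsulfanyl)-1-(trimethylsilyloxy)ethene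
Conditions: LiN(iPr)2, THF, −78 °C; Me3SiCl, −78 °C → rt
Reagents that add atoms: chlorotrimethylsilane, C[Si](C)(C)Cl
Why: Kinetic deprotonation of the thioester and O-silylation of the lithium enolate is the standard preparation of silyl ketene thioacetals; 2 is distilled and used as the Mukaiyama aldol nucleophile.

Step 2
Reactants: 3 di-tert-butyl oxalate; 4 but-3-en-1-ylmagnesium bromide
Product: 5 tert-butyl 2-oxohex-5-enoate
Conditions: 4 added to excess 3, THF, −78 °C; 1 M HCl, −78 → 0 °C
Reagents that add atoms: none
Why: Mono-addition of a Grignard reagent to a dialkyl oxalate; the magnesium hemiketal alkoxide persists at −78 °C and collapses to the keto ester only on quench, so a second addition is suppressed.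

Step 3
Reactants: 5 tert-butyl 2-oxohex-5-enoate; 2 1-(tert-butylsulfanyl)-1-(trimethylsilyloxy)ethene
Product: 7 tert-butyl (2R)-2-[2-(tert-butylsulfanyl)-2-oxoethyl]-2-hydroxyhex-5-enoate, via O-trimethylsilyl aldol adduct 6 (not isolated)
Conditions: Cu(OTf)2 (10 mol %), (R,R)-tBu-box (11 mol %), THF, −78 °C; then 1 M HCl, THF, rt
Reagents that add atoms: none
Why: Catalytic enantioselective Mukaiyama aldol addition to an α-keto ester; the 1,2-dicarbonyl unit chelates the divalent copper complex of 2,2'-(propane-2,2-diyl)bis[(4R)-4-tert-butyl-4,5-dihydro-1,3-oxazole] in a distorted square plane, a ligand tert-butyl group shields the si face of the ketone and 2 adds to the re face, which sets C2 as R; silyl transfer gives 6 and dilute acid frees the tertiary alcohol.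

Step 4
Reactants: 7 tert-butyl (2R)-2-[2-(tert-butylsulfanyl)-2-oxoethyl]-2-hydroxyhex-5-enoate
Product: 8 tert-butyl (2R)-2-hydroxy-2-{2-[methoxy(methyl)amino]-2-oxoethyl}hex-5-enoate
Conditions: MeNH(OMe)·HCl, AlMe3, CH2Cl2, 0 °C → rt
Reagents that add atoms: N,O-dimethylhydroxylamine hydrochloride, CNOC.Cl
Why: Weinreb amidation with the aluminium amide formed in the flask; the thioester is the better acyl donor and the hindered tert-butyl ester is left alone, and the amide removes the enolisable thioester before the base-mediated etherification.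

Step 5
Reactants: 8 tert-butyl (2R)-2-hydroxy-2-{2-[methoxy(methyl)amino]-2-oxoethyl}hex-5-enoate; 9 2,3-dibromoprop-1-ene
Product: 10 tert-butyl (2R)-2-[(2-bromoprop-2-en-1-yl)oxy]-2-{2-[methoxy(methyl)amino]-2-oxoethyl}hex-5-enoate
Conditions: NaH, Bu4NI (cat.), 9 (3 equiv), DMF, 0 °C → rt
Reagents that add atoms: none
Why: Williamson ether synthesis; the alkoxide α to the ester is stabilised, 9 is a small, reactive allylic bromide used in excess, and retro-aldol cleavage would have to expel an amide enolate and is not expected.

Step 6
Reactants: 11 5-bromo-2-methylpent-2-ene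
Product: 12 (2E)-5-bromo-2-methylpent-2-en-1-ol
Conditions: SeO2 (20 mol %), tBuOOH (3 equiv), salicylic acid (10 mol %), CH2Cl2, rt
Reagents that add atoms: tert-butyl hydroperoxide, CC(C)(C)OO
Why: Riley allylic oxidation with catalytic selenium dioxide; the ene reaction at the more substituted olefin terminus and the [2,3]-sigmatropic shift place the hydroxyl on the methyl group trans to the chain, which is the E geometry required.

Step 7
Reactants: 12 (2E)-5-bromo-2-methylpent-2-en-1-ol
Product: 13 {[(2E)-5-bromo-2-methylpent-2-en-1-yl]oxy}(tert-butyl)dimethylsilane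
Conditions: tBuMe2SiCl, imidazole, CH2Cl2, 0 °C → rt
Reagents that add atoms: tert-butyl(chloro)dimethylsilane, CC(C)(C)[Si](C)(C)Cl
Why: Standard silylation of a primary allylic alcohol; the silyl ether is inert to zinc insertion, palladium and ruthenium catalysis.

Step 8
Reactants: 10 tert-butyl (2R)-2-[(2-bromoprop-2-en-1-yl)oxy]-2-{2-[methoxy(methyl)amino]-2-oxoethyl}hex-5-enoate; 13 {[(2E)-5-bromo-2-methylpent-2-en-1-yl]oxy}(tert-butyl)dimethylsilane
Product: 15 tert-butyl (2R)-2-({(5E)-7-[(tert-butyldimethylsilyl)oxy]-6-methyl-2-methylidenehept-5-en-1-yl}oxy)-2-{2-[methoxy(methyl)amino]-2-oxoethyl}hex-5-enoate, via alkylzinc bromide 14 (not isolated)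
Conditions: 13, Zn dust, LiCl, THF, 50 °C; then 10, PdCl2(dppf) (5 mol %), THF, 50 °C
Reagents that add atoms: none
Why: Negishi sp3–sp2 coupling; zinc inserts into the primary C–Br bond of 13, zerovalent palladium adds oxidatively to the vinyl bromide of 10, and the wide-bite-angle dppf ligand favours reductive elimination over β-hydride elimination, while the organozinc leaves the ester and the Weinreb amide untouched.

Step 9
Reactants: 15 tert-butyl (2R)-2-({(5E)-7-[(tert-butyldimethylsilyl)oxy]-6-methyl-2-methylidenehept-5-en-1-yl}oxy)-2-{2-[methoxy(methyl)amino]-2-oxoethyl}hex-5-enoate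
Product: 16 tert-butyl (2R)-6-{(3E)-5-[(tert-butyldimethylsilyl)oxy]-4-methylpent-3-en-1-yl}-2-{2-[methoxy(methyl)amino]-2-oxoethyl}-2,3,4,7-tetrahydrooxepine-2-carboxylate
Conditions: RuCl2(=CHPh)(PCy3)(H2IMes) (second-generation Grubbs catalyst, 5 mol %), CH2Cl2 (5 mM), 40 °C
Reagents that add atoms: none
Why: Ring-closing metathesis between the terminal alkene and the 1,1-disubstituted allyl ether gives the seven-membered ring with the trisubstituted C5=C6 bond and loss of ethene; the trisubstituted side-chain olefin is too hindered and too remote to compete, and dilution suppresses dimerisation.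

Step 10
Reactants: 16 tert-butyl (2R)-6-{(3E)-5-[(tert-butyldimethylsilyl)oxy]-4-methylpent-3-en-1-yl}-2-{2-[methoxy(methyl)amino]-2-oxoethyl}-2,3,4,7-tetrahydrooxepine-2-carboxylate
Product: 17 tert-butyl (2R)-6-[(3E)-5-hydroxy-4-methylpent-3-en-1-yl]-2-{2-[methoxy(methyl)amino]-2-oxoethyl}-2,3,4,7-tetrahydrooxepine-2-carboxylate
Conditions: Bu4NF, THF, 0 °C
Reagents that add atoms: none
Why: Fluoride cleavage of a primary silyl ether; no ketone is present yet, so the basicity of the reagent is harmless to the β-alkoxy amide and the tert-butyl ester.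

Step 11
Reactants: 18 4-tert-butoxybenzaldehyde; 19 malonic acid
Product: 20 (2E)-3-(4-tert-butoxyphenyl)prop-2-enoic acid
Conditions: pyridine, piperidine (cat.), 90 °C
Reagents that add atoms: none
Why: Doebner–Knoevenagel condensation with decarboxylation gives the E-cinnamic acid; the aryl tert-butyl ether is stable to the basic medium.

Step 12
Reactants: 17 tert-butyl (2R)-6-[(3E)-5-hydroxy-4-methylpent-3-en-1-yl]-2-{2-[methoxy(methyl)amino]-2-oxoethyl}-2,3,4,7-tetrahydrooxepine-2-carboxylate; 20 (2E)-3-(4-tert-butoxyphenyl)prop-2-enoic acid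
Product: 21 tert-butyl (2R)-6-[(3E)-5-{[(2E)-3-(4-tert-butoxyphenyl)prop-2-enoyl]oxy}-4-methylpent-3-en-1-yl]-2-{2-[methoxy(methyl)amino]-2-oxoethyl}-2,3,4,7-tetrahydrooxepine-2-carboxylate
Conditions: EDC·HCl, DMAP (cat.), CH2Cl2, 0 °C → rt
Reagents that add atoms: none
Why: Steglich esterification of a primary allylic alcohol by acyl transfer at the carboxyl carbon, so the allylic C–O bond and the E geometry are not touched; it is done before the ynone exists because nucleophilic amines add to ynones.

Step 13
Reactants: 21 tert-butyl (2R)-6-[(3E)-5-{[(2E)-3-(4-tert-butoxyphenyl)prop-2-enoyl]oxy}-4-methylpent-3-en-1-yl]-2-{2-[methoxy(methyl)amino]-2-oxoethyl}-2,3,4,7-tetrahydrooxepine-2-carboxylate; 22 ethynylmagnesium bromide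
Product: 23 tert-butyl (2R)-6-[(3E)-5-{[(2E)-3-(4-tert-butoxyphenyl)prop-2-enoyl]oxy}-4-methylpent-3-en-1-yl]-2-(2-oxobut-3-yn-1-yl)-2,3,4,7-tetrahydrooxepine-2-carboxylate
Conditions: HC≡CMgBr (3 equiv), THF, −20 → 0 °C; poured into cold 1 M HCl
Reagents that add atoms: none
Why: Weinreb ketone synthesis; the chelated tetrahedral magnesium adduct holds until quench, the amide is activated by chelation with the ring oxygen while the conjugated, donor-substituted cinnamate and the hindered tert-butyl ester are poor electrophiles for this mild acetylide, and the cold acidic inverse quench protonates the released amine before it can add to the ynone.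

Step 14
Reactants: 23 tert-butyl (2R)-6-[(3E)-5-{[(2E)-3-(4-tert-butoxyphenyl)prop-2-enoyl]oxy}-4-methylpent-3-en-1-yl]-2-(2-oxobut-3-yn-1-yl)-2,3,4,7-tetrahydrooxepine-2-carboxylate; 24 2-methoxyfuran
Product: 26 tert-butyl (2R)-6-[(3E)-5-{[(2E)-3-(4-tert-butoxyphenyl)prop-2-enoyl]oxy}-4-methylpent-3-en-1-yl]-2-[2-(5-hydroxy-2-methoxyphenyl)-2-oxoethyl]-2,3,4,7-tetrahydrooxepine-2-carboxylate, via methoxy-oxanorbornadiene 25 (not isolated)
Conditions: 24 (3 equiv), CH2Cl2, 0 °C → rt (40 °C if required), acid-free glassware, dark
Reagents that add atoms: none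
Why: The electron-rich furan and the polarised ynone combine in an asynchronous [4+2] cycloaddition in which the unsubstituted C5 of 24 bonds first to the terminal alkyne carbon and the methoxy-bearing C2 then closes onto the acyl-bearing carbon, giving the 1-methoxy-2-acyl-7-oxanorbornadiene 25. The bridging C–O bond at the methoxy-substituted bridgehead then ionises to a methoxy-stabilised cation and the proton at the other bridgehead is lost, so the bridge oxygen ends as the phenol meta to the ketone and the methoxy group sits ortho to it. The closest known reaction type is the cycloaddition and ring-opening aromatisation of 2-alkoxyfurans with acetylenic ketones and esters to 4-alkoxyphenols. The six-membered carbocycle of ring A is closed by an intermolecular [4+2] cycloaddition that makes both new ring bonds in one operation. No stereocentre is created that persists: the two bridgehead centres of 25 are erased on aromatisation and the remote C2 centre of the oxepine is not touched. The step needs regioselectivity in the addition and in the bridge opening and chemoselectivity for the ynone; the first is secured by pairing the most nucleophilic furan carbon with the β-carbon of the ynone, the second by the methoxy donor, and the third because the cinnamate and the trisubstituted alkenes are far poorer 2π partners at room temperature. Acid-free conditions keep 24 from hydrolysing and the β-alkoxy ketone from eliminating.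

Step 15
Reactants: 26 tert-butyl (2R)-6-[(3E)-5-{[(2E)-3-(4-tert-butoxyphenyl)prop-2-enoyl]oxy}-4-methylpent-3-en-1-yl]-2-[2-(5-hydroxy-2-methoxyphenyl)-2-oxoethyl]-2,3,4,7-tetrahydrooxepine-2-carboxylate
Product: 28 tert-butyl (2R)-6-[(3E)-5-{[(2E)-3-(4-tert-butoxyphenyl)prop-2-enoyl]oxy}-4-methylpent-3-en-1-yl]-2-[2-(2,5-dihydroxyphenyl)-2-oxoethyl]-2,3,4,7-tetrahydrooxepine-2-carboxylate, via acylbenzoquinone 27 (not isolated)
Conditions: PhI(OAc)2 (1.1 equiv), MeCN/H2O (4:1), 0 °C; then aq Na2S2O4, EtOAc, rt
Reagents that add atoms: water, O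
Why: Oxidative demethylation of a 4-methoxyphenol; the trivalent iodine reagent oxidises the phenol, water adds at the methoxy-bearing carbon and methanol is lost to give quinone 27, which dithionite reduces at once to the hydroquinone; the coumarate ring is an aryl ether at this stage and is not oxidised, and no Lewis acid meets the tert-butyl groups or the allylic C–O bonds.

Step 16
Reactants: 28 tert-butyl (2R)-6-[(3E)-5-{[(2E)-3-(4-tert-butoxyphenyl)prop-2-enoyl]oxy}-4-methylpent-3-en-1-yl]-2-[2-(2,5-dihydroxyphenyl)-2-oxoethyl]-2,3,4,7-tetrahydrooxepine-2-carboxylate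
Product: 29 (2R)-2-[2-(2,5-dihydroxyphenyl)-2-oxoethyl]-6-[(3E)-5-{[(2E)-3-(4-hydroxyphenyl)prop-2-enoyl]oxy}-4-methylpent-3-en-1-yl]-2,3,4,7-tetrahydrooxepine-2-carboxylic acid
Conditions: CF3CO2H/CH2Cl2 (1:4), anisole (10 equiv), 0 °C → rt
Reagents that add atoms: none
Why: Acidolysis of the tert-butyl ester and the aryl tert-butyl ether by loss of the tert-butyl cation as isobutene, with anisole as cation trap; both olefins carry an electron-withdrawing allylic oxygen and resist protonation, and the low temperature keeps the β-alkoxy ketone from eliminating.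

## Compound list

1 | S-tert-butyl ethanethioate | CC(=O)SC(C)(C)C | starting material
2 | 1-(tert-butylsulfanyl)-1-(trimethylsilyloxy)ethene | C=C(O[Si](C)(C)C)SC(C)(C)C | intermediate
3 | di-tert-butyl oxalate | CC(C)(C)OC(=O)C(=O)OC(C)(C)C | starting material
4 | but-3-en-1-ylmagnesium bromide | C=CCC[Mg]Br | starting material
5 | tert-butyl 2-oxohex-5-enoate | C=CCCC(=O)C(=O)OC(C)(C)C | intermediate
6 | tert-butyl (2R)-2-[2-(tert-butylsulfanyl)-2-oxoethyl]-2-(trimethylsilyloxy)hex-5-enoate | C=CCC[C@@](CC(=O)SC(C)(C)C)(C(=O)OC(C)(C)C)O[Si](C)(C)C | intermediate (not isolated)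
7 | tert-butyl (2R)-2-[2-(tert-butylsulfanyl)-2-oxoethyl]-2-hydroxyhex-5-enoate | C=CCC[C@@](CC(=O)SC(C)(C)C)(C(=O)OC(C)(C)C)O | intermediate
8 | tert-butyl (2R)-2-hydroxy-2-{2-[methoxy(methyl)amino]-2-oxoethyl}hex-5-enoate | C=CCC[C@@](CC(=O)N(C)OC)(C(=O)OC(C)(C)C)O | intermediate
9 | 2,3-dibromoprop-1-ene | C=C(Br)CBr | starting material
10 | tert-butyl (2R)-2-[(2-bromoprop-2-en-1-yl)oxy]-2-{2-[methoxy(methyl)amino]-2-oxoethyl}hex-5-enoate | C=CCC[C@@](CC(=O)N(C)OC)(C(=O)OC(C)(C)C)OCC(Br)=C | intermediate
11 | 5-bromo-2-methylpent-2-ene | CC(C)=CCCBr | starting material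
12 | (2E)-5-bromo-2-methylpent-2-en-1-ol | OC/C(C)=C/CCBr | intermediate
13 | {[(2E)-5-bromo-2-methylpent-2-en-1-yl]oxy}(tert-butyl)dimethylsilane | CC(C)(C)[Si](C)(C)OC/C(C)=C/CCBr | intermediate
14 | bromo{(3E)-5-[(tert-butyldimethylsilyl)oxy]-4-methylpent-3-en-1-yl}zinc | CC(C)(C)[Si](C)(C)OC/C(C)=C/CC[Zn]Br | intermediate (not isolated)
15 | tert-butyl (2R)-2-({(5E)-7-[(tert-butyldimethylsilyl)oxy]-6-methyl-2-methylidenehept-5-en-1-yl}oxy)-2-{2-[methoxy(methyl)amino]-2-oxoethyl}hex-5-enoate | C=CCC[C@@](CC(=O)N(C)OC)(C(=O)OC(C)(C)C)OCC(=C)CC/C=C(\C)CO[Si](C)(C)C(C)(C)C | intermediate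
16 | tert-butyl (2R)-6-{(3E)-5-[(tert-butyldimethylsilyl)oxy]-4-methylpent-3-en-1-yl}-2-{2-[methoxy(methyl)amino]-2-oxoethyl}-2,3,4,7-tetrahydrooxepine-2-carboxylate | CC(C)(C)[Si](C)(C)OC/C(C)=C/CCC1=CCC[C@@](CC(=O)N(C)OC)(C(=O)OC(C)(C)C)OC1 | intermediate
17 | tert-butyl (2R)-6-[(3E)-5-hydroxy-4-methylpent-3-en-1-yl]-2-{2-[methoxy(methyl)amino]-2-oxoethyl}-2,3,4,7-tetrahydrooxepine-2-carboxylate | OC/C(C)=C/CCC1=CCC[C@@](CC(=O)N(C)OC)(C(=O)OC(C)(C)C)OC1 | intermediate
18 | 4-tert-butoxybenzaldehyde | CC(C)(C)Oc1ccc(C=O)cc1 | starting material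
19 | malonic acid | OC(=O)CC(=O)O | starting material
20 | (2E)-3-(4-tert-butoxyphenyl)prop-2-enoic acid | CC(C)(C)Oc1ccc(/C=C/C(=O)O)cc1 | intermediate
21 | tert-butyl (2R)-6-[(3E)-5-{[(2E)-3-(4-tert-butoxyphenyl)prop-2-enoyl]oxy}-4-methylpent-3-en-1-yl]-2-{2-[methoxy(methyl)amino]-2-oxoethyl}-2,3,4,7-tetrahydrooxepine-2-carboxylate | CC(C)(C)Oc1ccc(/C=C/C(=O)OC/C(C)=C/CCC2=CCC[C@@](CC(=O)N(C)OC)(C(=O)OC(C)(C)C)OC2)cc1 | intermediate
22 | ethynylmagnesium bromide | C#C[Mg]Br | starting material
23 | tert-butyl (2R)-6-[(3E)-5-{[(2E)-3-(4-tert-butoxyphenyl)prop-2-enoyl]oxy}-4-methylpent-3-en-1-yl]-2-(2-oxobut-3-yn-1-yl)-2,3,4,7-tetrahydrooxepine-2-carboxylate | CC(C)(C)Oc1ccc(/C=C/C(=O)OC/C(C)=C/CCC2=CCC[C@@](CC(=O)C#C)(C(=O)OC(C)(C)C)OC2)cc1 | intermediate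
24 | 2-methoxyfuran | COc1ccco1 | starting material
25 | tert-butyl (2R)-6-[(3E)-5-{[(2E)-3-(4-tert-butoxyphenyl)prop-2-enoyl]oxy}-4-methylpent-3-en-1-yl]-2-[2-(1-methoxy-7-oxabicyclo[2.2.1]hepta-2,5-dien-2-yl)-2-oxoethyl]-2,3,4,7-tetrahydrooxepine-2-carboxylate (both bridgehead configurations) | CC(C)(C)Oc1ccc(/C=C/C(=O)OC/C(C)=C/CCC2=CCC[C@@](CC(=O)C3=CC4C=CC3(OC)O4)(C(=O)OC(C)(C)C)OC2)cc1 | intermediate (not isolated)
26 | tert-butyl (2R)-6-[(3E)-5-{[(2E)-3-(4-tert-butoxyphenyl)prop-2-enoyl]oxy}-4-methylpent-3-en-1-yl]-2-[2-(5-hydroxy-2-methoxyphenyl)-2-oxoethyl]-2,3,4,7-tetrahydrooxepine-2-carboxylate | CC(C)(C)Oc1ccc(/C=C/C(=O)OC/C(C)=C/CCC2=CCC[C@@](CC(=O)c3cc(O)ccc3OC)(C(=O)OC(C)(C)C)OC2)cc1 | intermediate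
27 | tert-butyl (2R)-6-[(3E)-5-{[(2E)-3-(4-tert-butoxyphenyl)prop-2-enoyl]oxy}-4-methylpent-3-en-1-yl]-2-[2-(3,6-dioxocyclohexa-1,4-dien-1-yl)-2-oxoethyl]-2,3,4,7-tetrahydrooxepine-2-carboxylate | CC(C)(C)Oc1ccc(/C=C/C(=O)OC/C(C)=C/CCC2=CCC[C@@](CC(=O)C3=CC(=O)C=CC3=O)(C(=O)OC(C)(C)C)OC2)cc1 | intermediate (not isolated)
28 | tert-butyl (2R)-6-[(3E)-5-{[(2E)-3-(4-tert-butoxyphenyl)prop-2-enoyl]oxy}-4-methylpent-3-en-1-yl]-2-[2-(2,5-dihydroxyphenyl)-2-oxoethyl]-2,3,4,7-tetrahydrooxepine-2-carboxylate | CC(C)(C)Oc1ccc(/C=C/C(=O)OC/C(C)=C/CCC2=CCC[C@@](CC(=O)c3cc(O)ccc3O)(C(=O)OC(C)(C)C)OC2)cc1 | intermediate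
29 | (2R)-2-[2-(2,5-dihydroxyphenyl)-2-oxoethyl]-6-[(3E)-5-{[(2E)-3-(4-hydroxyphenyl)prop-2-enoyl]oxy}-4-methylpent-3-en-1-yl]-2,3,4,7-tetrahydrooxepine-2-carboxylic acid (CNP0602535.1) | C/C(=C\CCC1=CCC[C@@](CC(=O)c2cc(O)ccc2O)(C(=O)O)OC1)COC(=O)/C=C/c1ccc(O)cc1 | target

## Step count and least certain steps

Total step count: 16. Longest linear sequence: 12 steps (steps 2, 3, 4, 5, 8, 9, 10, 12, 13, 14, 15, 16).

**Step 14 (key step).** The most likely failure is interruption after the first C–C bond. The zwitterion formed when furan C5 adds to the alkyne terminus may lose a proton instead of closing, which would end in vinylogous substitution of the furan. Alternatively 24 may be consumed by acid-induced hydrolysis and polymerisation before it reacts, which is more likely on a dilute, valuable ynone than in simple cases. Fallback: ring A is brought in intact, setting out from 21 and returning at 28.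
- 2,5-Dimethoxyphenylmagnesium bromide (commercial, THF, −20 °C) is added to the Weinreb amide 21 to give the 2,5-dimethoxyphenyl ketone F1.
- (NH4)2Ce(NO3)6 in aqueous acetonitrile at 0 °C oxidises the dimethoxyarene of F1 to acylquinone 27.
- Na2S2O4 reduces 27 in the same work-up, which rejoins the route at 28.

**Step 5.** The most likely failure is slow O-alkylation of the hindered tertiary alkoxide, so that base-induced dehydrobromination of 9 or fragmentation of the alkoxide takes over. Fallback: an acid-catalysed etherification that forms no alkoxide, setting out from 8 and returning at 10.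
- 2-Bromoprop-2-en-1-ol and trichloroacetonitrile (cat. DBU) give 2-bromoprop-2-en-1-yl 2,2,2-trichloroethanimidate F2.
- F2 alkylates 8 under catalytic CF3SO3H in cyclohexane/CH2Cl2 at 0 °C to give 10.

**Step 13.** The most likely failures are loss of chemoselectivity (attack of the acetylide on the cinnamate carbonyl or its β-carbon during the slow amide addition) and conjugate addition of the released N,O-dimethylhydroxylamine to the ynone during work-up. Fallback: the amide is taken to the aldehyde first, setting out from 21 and returning at 23.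
- Cp2Zr(H)Cl (THF, rt) reduces the Weinreb amide selectively to the aldehyde F3.
- HC≡CMgBr at −78 °C adds to the aldehyde only and gives the propargylic alcohol F4 as a mixture of carbinol epimers.
- Dess–Martin periodinane oxidises F4 to 23.

**Step 3.** The most likely failure is erosion of facial discrimination or slow turnover, because 5 carries a larger alkyl group and a bulkier ester than the pyruvates on which the model rests. Fallback: racemic synthesis and classical resolution, setting out from 5 and 2 and returning at 7.
- Aldol addition under achiral catalysis (Cu(OTf)2 without ligand, then 1 M HCl) gives the racemic adduct F5.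
- CF3CO2H removes the tert-butyl ester to give the racemic hydroxy acid F6.
- Fractional crystallisation of its cinchonine or cinchonidine salt, where the alkaloid is chosen for the required enantiomer, and acidification give the (R)-acid F7.
- tert-Butyl 2,2,2-trichloroacetimidate (cat. BF3·OEt2) re-esterifies F7 to 7.

**Step 15.** The most likely failures are capture of the highly electrophilic acylquinone 27 by water, acetate or a side-chain alkene before it is reduced, or over-oxidation of the product hydroquinone. Fallback: chelation-controlled Lewis-acid dealkylation, setting out from 26 and returning directly at 29. BCl3 with pentamethylbenzene in CH2Cl2 (−78 → 0 °C) removes the methyl group next to the carbonyl together with both tert-butyl groups, so step 16 is skipped and no new compound is made.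

## Further compounds

F1 | step 14 | tert-butyl (2R)-6-[(3E)-5-{[(2E)-3-(4-tert-butoxyphenyl)prop-2-enoyl]oxy}-4-methylpent-3-en-1-yl]-2-[2-(2,5-dimethoxyphenyl)-2-oxoethyl]-2,3,4,7-tetrahydrooxepine-2-carboxylate | CC(C)(C)Oc1ccc(/C=C/C(=O)OC/C(C)=C/CCC2=CCC[C@@](CC(=O)c3cc(OC)ccc3OC)(C(=O)OC(C)(C)C)OC2)cc1
F2 | step 5 | 2-bromoprop-2-en-1-yl 2,2,2-trichloroethanimidate | C=C(Br)COC(=N)C(Cl)(Cl)Cl
F3 | step 13 | tert-butyl (2R)-6-[(3E)-5-{[(2E)-3-(4-tert-butoxyphenyl)prop-2-enoyl]oxy}-4-methylpent-3-en-1-yl]-2-(2-oxoethyl)-2,3,4,7-tetrahydrooxepine-2-carboxylate | CC(C)(C)Oc1ccc(/C=C/C(=O)OC/C(C)=C/CCC2=CCC[C@@](CC=O)(C(=O)OC(C)(C)C)OC2)cc1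
F4 | step 13 | tert-butyl (2R)-6-[(3E)-5-{[(2E)-3-(4-tert-butoxyphenyl)prop-2-enoyl]oxy}-4-methylpent-3-en-1-yl]-2-(2-hydroxybut-3-yn-1-yl)-2,3,4,7-tetrahydrooxepine-2-carboxylate (both carbinol epimers) | CC(C)(C)Oc1ccc(/C=C/C(=O)OC/C(C)=C/CCC2=CCC[C@@](CC(O)C#C)(C(=O)OC(C)(C)C)OC2)cc1
F5 | step 3 | tert-butyl 2-[2-(tert-butylsulfanyl)-2-oxoethyl]-2-hydroxyhex-5-enoate (racemic) | C=CCCC(O)(CC(=O)SC(C)(C)C)C(=O)OC(C)(C)C
F6 | step 3 | 2-[2-(tert-butylsulfanyl)-2-oxoethyl]-2-hydroxyhex-5-enoic acid (racemic) | C=CCCC(O)(CC(=O)SC(C)(C)C)C(=O)O
F7 | step 3 | (2R)-2-[2-(tert-butylsulfanyl)-2-oxoethyl]-2-hydroxyhex-5-enoic acid | C=CCC[C@@](CC(=O)SC(C)(C)C)(C(=O)O)O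
F0 | step 15 | none | none
A1 | alternative 1 | 2-(trimethylsilyl)ethyl (2R)-2-{[2,5-bis(tert-butyldimethylsilyloxy)phenyl]ethynyl}-6-bromo-7-methoxy-2,3,4,7-tetrahydrooxepine-2-carboxylate (C7 epimers) | BrC1=CCC[C@@](C#Cc2cc(O[Si](C)(C)C(C)(C)C)ccc2O[Si](C)(C)C(C)(C)C)(C(=O)OCC[Si](C)(C)C)OC1OC
A2 | alternative 1 | 2-(trimethylsilyl)ethyl (3R)-3-{[2,5-bis(tert-butyldimethylsilyloxy)phenyl]ethynyl}-7,7-dibromo-2-oxabicyclo[4.1.0]heptane-3-carboxylate (ring-fusion epimers) | BrC1(Br)C2CC[C@@](C#Cc3cc(O[Si](C)(C)C(C)(C)C)ccc3O[Si](C)(C)C(C)(C)C)(C(=O)OCC[Si](C)(C)C)OC12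
A3 | alternative 2 | 2-(trimethylsilyl)ethyl (2R)-2-{2-[2,5-bis(tert-butyldimethylsilyloxy)phenyl]-2-oxoethyl}-6-{(3E)-5-[(tert-butyldimethylsilyl)oxy]-4-methylpent-3-en-1-yl}-2,3,4,7-tetrahydrooxepine-2-carboxylate | CC(C)(C)[Si](C)(C)OC/C(C)=C/CCC1=CCC[C@@](CC(=O)c2cc(O[Si](C)(C)C(C)(C)C)ccc2O[Si](C)(C)C(C)(C)C)(C(=O)OCC[Si](C)(C)C)OC1
A4 | alternative 2 | 2-(trimethylsilyl)ethyl (2R,5Z,9E)-2-{2-[2,5-bis(tert-butyldimethylsilyloxy)phenyl]-2-oxoethyl}-11-[(tert-butyldimethylsilyl)oxy]-2-(methoxymethoxy)-10-methyl-6-(trimethylsilyl)undeca-5,9-dienoate | CC(C)(C)[Si](C)(C)OC/C(C)=C/CC/C(=C/CC[C@@](CC(=O)c1cc(O[Si](C)(C)C(C)(C)C)ccc1O[Si](C)(C)C(C)(C)C)(C(=O)OCC[Si](C)(C)C)OCOC)[Si](C)(C)C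
A5 | alternative 3 | 2-(trimethylsilyl)ethyl (2R)-2-({2-[2,5-bis(tert-butyldimethylsilyloxy)phenyl]-1,3-dioxolan-2-yl}methyl)-6-oxooxepane-2-carboxylate | O=C1CCC[C@@](CC2(OCCO2)c3cc(O[Si](C)(C)C(C)(C)C)ccc3O[Si](C)(C)C(C)(C)C)(C(=O)OCC[Si](C)(C)C)OC1
A6 | alternative 3 | 2-(trimethylsilyl)ethyl (2R)-2-({2-[2,5-bis(tert-butyldimethylsilyloxy)phenyl]-1,3-dioxolan-2-yl}methyl)-7-diazo-2-hydroxy-6-oxoheptanoate | [N-]=[N+]=CC(=O)CCC[C@@](CC1(OCCO1)c2cc(O[Si](C)(C)C(C)(C)C)ccc2O[Si](C)(C)C(C)(C)C)(C(=O)OCC[Si](C)(C)C)O
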